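The route rests on breaking the bond between the quaternary lactam α-carbon C6 (ring D) and the enone β-carbon C13 (ring C). Because C6 is bonded directly to C13, while the ring-B methylene C11 already links C10 to the enone α-carbon C12, a lactam enolate can displace chloride from a tethered 3-chlorocyclohexenone. This one operation closes ring B, completes the 2-azabicyclo[3.3.1]nonane and fixes the C6 quaternary centre. The substrate is an N-PMB δ-lactam with the stereodefined C10/C18 pair, the chloroenone arm on C10 and an acrylate arm on C6, which makes C6–H the most acidic site and later delivers the ester enolate for ring A.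

Key step: step 13

Remarks on the chemistry (one line each):
- Labels: N8; C7 lactam C=O; C6 lactam α-carbon; C18 quaternary carbon bearing C19H2O and the arm C20–C22; C10 CH bearing C11H2; C9 NCH2; ring C = C12 (enone α) C13 (enone β) C14 C15 C16 C17 (C=O); ester arm C5 C4 C3; ring E arm C20–C24 with the methyl on C23. Rings: A = C4 C5 C6 C13 C14; B = C6 C13 C12 C11 C10 C18; D = N8 C7 C6 C18 C10 C9; E = N8 C9 C10 C18 C20–C24. PMB = 4-methoxybenzyl; TBDPS = tert-butyldiphenylsilyl.
- Assumption: the C23 methyl configuration of the target is taken to be the more stable one on the strapped nine-membered ring E; C23 is α to the C22 ketone and equilibrates under the basic ring closure.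
- C6 in 17–24 is an epimer mixture (erased by enolisation in step 13); C4 in 28–30 and C22 in 36 are likewise uncontrolled and are erased in steps 17 and 21.
- The ester arm is carried through the key step as its (E)-acrylate (same carbon skeleton), because a plain N-alkyl lactam α-C–H is far less acidic than the ketone and ester C–H bonds of the substrate.
- Ring A is not closed by base on the free ene-1,4-dione, because 2,3-dialkylcyclohex-2-ene-1,4-diones tautomerise to hydroquinones; one carbonyl is masked first.

Step 1
Reactants: 1 2,2-dimethoxyacetaldehyde; 2 nitromethane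
Product: 5 (E)-3,3-dimethoxy-1-nitroprop-1-ene, via nitro alcohol 3 (not isolated), via trifluoroacetate 4 (not isolated)
Conditions: K2CO3 (cat.), THF/H2O, 0 °C → rt; then (CF3CO)2O, Et3N, CH2Cl2, −15 °C
Reagents that add atoms: none
Why: Henry (nitroaldol) addition followed by E1cB loss of trifluoroacetate should give the conjugated (E)-nitroalkene, the thermodynamically favoured geometry; no stereocentre is carried on.

Step 2
Reactants: 5 (E)-3,3-dimethoxy-1-nitroprop-1-ene; 6 methyl 4-oxobutanoate
Product: 7 methyl (3S,4S)-3-formyl-5,5-dimethoxy-4-(nitromethyl)pentanoate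
Conditions: (R)-2-[diphenyl(trimethylsilyloxy)methyl]pyrrolidine (10 mol%), 4-nitrophenol (10 mol%), toluene, 0 °C
Reagents that add atoms: none
Why: Enamine-catalysed Michael addition of an aldehyde to a nitroalkene (Hayashi–Jørgensen catalyst): the anti-enamine of 6 should attack 5 through the usual synclinal open transition state on the face left free by the diarylsilyloxymethyl group, which with the (R)-catalyst sets C10 as S (syn adduct; the C18 centre formed here is erased in step 6).

Step 3
Reactants: 7 methyl (3S,4S)-3-formyl-5,5-dimethoxy-4-(nitromethyl)pentanoate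
Product: 8 (2S,3S)-4,4-dimethoxy-2-(2-methoxy-2-oxoethyl)-3-(nitromethyl)butanoic acid
Conditions: NaClO2, NaH2PO4, 2-methyl-2-butene, t-BuOH/H2O, 0 °C → rt
Reagents that add atoms: sodium chlorite, [Na+].[O-]Cl=O
Why: Pinnick oxidation converts the aldehyde into the acid under buffered conditions that should leave the acetal, the nitro group and the α-centre untouched.

Step 4
Reactants: 8 (2S,3S)-4,4-dimethoxy-2-(2-methoxy-2-oxoethyl)-3-(nitromethyl)butanoic acid
Product: 10 (4S,5S)-5-(dimethoxymethyl)-2-oxopiperidine-4-carboxylic acid, via amino acid 9 (not isolated)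
Conditions: H2 (4 bar), Raney Ni, MeOH, rt; then Et3N, 60 °C
Reagents that add atoms: none
Why: Hydrogenation of the nitro group gives the primary amine, which should close the six-membered lactam by aminolysis of the methyl ester (the free carboxylate cannot acylate, so no pyrrolidinone forms); C10 is not affected.

Step 5
Reactants: 10 (4S,5S)-5-(dimethoxymethyl)-2-oxopiperidine-4-carboxylic acid
Product: 11 4-methoxybenzyl (4S,5S)-5-(dimethoxymethyl)-1-(4-methoxybenzyl)-2-oxopiperidine-4-carboxylate
Conditions: NaH (2.4 equiv), 4-methoxybenzyl chloride, n-Bu4NI (cat.), DMF, 0 °C → rt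
Reagents that add atoms: 4-methoxybenzyl chloride, COc1ccc(CCl)cc1
Why: Double Williamson-type alkylation: the sodium carboxylate and the sodium lactamate are both benzylated, which gives the ester needed for enolate formation and blocks N8 (any epimerisation at C18 is irrelevant).

Step 6
Reactants: 11 4-methoxybenzyl (4S,5S)-5-(dimethoxymethyl)-1-(4-methoxybenzyl)-2-oxopiperidine-4-carboxylate; 12 allyl bromide
Product: 13 4-methoxybenzyl (4S,5S)-4-allyl-5-(dimethoxymethyl)-1-(4-methoxybenzyl)-2-oxopiperidine-4-carboxylate
Conditions: KN(SiMe3)2, THF, −78 °C; allyl bromide, −78 → −30 °C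
Reagents that add atoms: none
Why: Ester enolate alkylation: KN(SiMe3)2 deprotonates only the ester α-position C18 (the lactam α-CH2 is too weakly acidic) and allyl bromide should enter anti to the neighbouring C10 acetal substituent, which A1,3 strain holds pseudoaxial over one enolate face, so that allyl ends trans and the carboxyl carbon C19 cis to C11 (sets C18).

Step 7
Reactants: 13 4-methoxybenzyl (4S,5S)-4-allyl-5-(dimethoxymethyl)-1-(4-methoxybenzyl)-2-oxopiperidine-4-carboxylate
Product: 14 (4S,5S)-4-allyl-5-(dimethoxymethyl)-4-(hydroxymethyl)-1-(4-methoxybenzyl)piperidin-2-one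
Conditions: LiBH4, MeOH (1 equiv), THF, 0 → 40 °C
Reagents that add atoms: none
Why: Chemoselective hydride reduction: LiBH4 reduces the benzylic ester to the neopentyl primary alcohol and should not touch the tertiary lactam, the acetal or the alkene.

Step 8
Reactants: 14 (4S,5S)-4-allyl-5-(dimethoxymethyl)-4-(hydroxymethyl)-1-(4-methoxybenzyl)piperidin-2-one
Product: 15 (4S,5S)-4-allyl-4-[(tert-butyldiphenylsilyloxy)methyl]-5-(dimethoxymethyl)-1-(4-methoxybenzyl)piperidin-2-one
Conditions: t-BuPh2SiCl, imidazole, DMF, rt
Reagents that add atoms: tert-butyl(chloro)diphenylsilane, CC(C)(C)[Si](Cl)(c1ccccc1)c1ccccc1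
Why: Silyl ether formation on the only hydroxyl group; the TBDPS group is chosen because it should survive aqueous acid, (NH4)2Ce(NO3)6 and base.

Step 9
Reactants: 15 (4S,5S)-4-allyl-4-[(tert-butyldiphenylsilyloxy)methyl]-5-(dimethoxymethyl)-1-(4-methoxybenzyl)piperidin-2-one; 16 methyl acrylate
Product: 19 methyl (E)-3-[4-allyl-4-(TBDPS-oxymethyl)-5-(dimethoxymethyl)-1-PMB-2-oxopiperidin-3-yl]acrylate (C6 epimers; C10 and C18 as in 15), via selenide 17 (not isolated), via selenoxide 18 (not isolated)
Conditions: LiN(i-Pr)2, THF, −78 °C; methyl acrylate; PhSeBr; then H2O2 (30%), pyridine, CH2Cl2, 0 °C → rt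
Reagents that add atoms: none
Why: Michael addition of the lactam lithium enolate (the only acidic C–H left) to methyl acrylate, selenenylation of the resulting ester enolate and selenoxide syn-elimination (possible only towards C5) should give the (E)-acrylate arm; the C6 configuration is immaterial because C6 is enolised in step 13.

Step 10
Reactants: 19 acrylate lactam acetal
Product: 20 methyl (E)-3-[4-allyl-4-(TBDPS-oxymethyl)-5-formyl-1-PMB-2-oxopiperidin-3-yl]acrylate (C6 epimers)
Conditions: pyridinium p-toluenesulfonate, acetone/H2O (10:1), 50 °C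
Reagents that add atoms: water, O
Why: Acid-catalysed acetal hydrolysis should unmask the C11 aldehyde; the quaternary neighbour C18 disfavours enolisation towards C10, and the silyl ether survives.

Step 11
Reactants: 20 lactam aldehyde; 21 cyclohexane-1,3-dione
Product: 23 lactam-tethered 2-alkylcyclohexane-1,3-dione (C11 joined to C12; C6 epimers), via alkylidene dione 22 (not isolated)
Conditions: Hantzsch ester, L-proline (20 mol%), CH2Cl2, rt
Reagents that add atoms: none
Why: Organocatalytic reductive alkylation (Knoevenagel condensation followed by Hantzsch-ester transfer hydrogenation of the alkylidene dione) should attach C11 to C12 cleanly at carbon, avoiding the O-alkylation that plagues direct alkylation of 1,3-diones.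

Step 12
Reactants: 23 lactam-tethered 2-alkylcyclohexane-1,3-dione
Product: 24 lactam-tethered β-chloroenone (3-chlorocyclohex-2-enone arm on C10; (E)-acrylate arm on C6; C18 with CH2OTBDPS and allyl; N-PMB; C6 epimers)
Conditions: (COCl)2, DMF (cat.), CH2Cl2, 0 °C
Reagents that add atoms: oxalyl chloride, O=C(Cl)C(=O)Cl
Why: Conversion of the vinylogous acid into the vinylogous acid chloride with the Vilsmeier-type reagent; the 2-substituted 1,3-dione is symmetric, so only one 3-chloro-enone can form.

Step 13
Reactants: 24 lactam-tethered β-chloroenone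
Product: 25 tricyclic enone lactam (rings B C D closed; C6 quaternary with the (E)-acrylate arm; C18 with CH2OTBDPS and allyl; N-PMB)
Conditions: KOt-Bu (1.1 equiv), THF/t-BuOH (10:1), 0.01 M, −20 °C → rt
Reagents that add atoms: none
Why: KOt-Bu removes the C6–H, which is α to the lactam carbonyl and vinylogously α to the ester and therefore the most acidic C–H in 24, and the extended enolate adds through C6 to the chlorine-bearing β-carbon C13, after which the ketone enolate so formed expels chloride and the enone is restored (intramolecular conjugate addition–elimination, a vinylogous acyl substitution). The closest known reaction type is the addition–elimination of malonate-type and amide enolates on 3-halocycloalk-2-enones, with the palladium-catalysed intramolecular enolate alkenylation as its organometallic counterpart. Ring B closes in the 6-endo-trig mode (C12 and C13 both lie in the new ring) and forms the carbocyclic half of the 2-azabicyclo[3.3.1]nonane. The new quaternary centre C6 is controlled by C10, because the one-carbon link C11 can carry C13 only to the enolate face cis to itself, so C6 follows from the C10/C18 pair set in steps 2 and 6. The step needs C- over O-attack, α- over γ-attack of the dienolate and substitution over carbonyl addition: the first two are secured by ring size (six against eight), the third by the reversibility of the aldol-type addition against the irreversible loss of chloride, and the N-PMB group blocks the competing six-membered aza-substitution.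

Step 14
Reactants: 25 tricyclic enone lactam
Product: 26 tricyclic ene-1,4-dione (C14 and C17 both C=O)
Conditions: Rh2(cap)4 (1 mol%), t-BuOOH (5 equiv, decane solution), ClCH2CH2Cl, 40 °C
Reagents that add atoms: tert-butyl hydroperoxide, CC(C)(C)OO
Why: Allylic (γ-methylene) oxidation of an enone to the ene-1,4-dione by the tert-butylperoxy radical: the C14–H bonds are the weakest in 25 because the radical is delocalised over the enone, and base-free conditions are chosen because such ene-diones tautomerise to hydroquinones with base (26 is taken on at once).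

Step 15
Reactants: 26 tricyclic ene-1,4-dione
Product: 27 C17 ethylene ketal of the ene-dione (C14 ketone free)
Conditions: (Me3SiOCH2)2, Me3SiOTf (5 mol%), CH2Cl2, −78 → −30 °C
Reagents that add atoms: 1,2-bis(trimethylsilyloxy)ethane, C[Si](C)(C)OCCO[Si](C)(C)C
Why: Noyori ketalisation under kinetic conditions should select the C17 carbonyl, flanked only by the ring-B methylene, over the C14 carbonyl buried beside the quaternary C6 and its acrylate arm (the steric bias that allows monoketalisation of ketoisophorone), and it removes the risk of aromatising ring C.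

Step 16
Reactants: 27 C17 ethylene ketal of the ene-dione
Product: 28 tetracyclic β-hydroxy ester (ring A closed; C14 tertiary OH cis to C7; C4 epimers; C17 ketal)
Conditions: [(Ph3P)CuH]6 (0.5 equiv), toluene/THF, −40 → 0 °C; aq. NH4Cl
Reagents that add atoms: none
Why: Reductive aldol cyclisation (Stryker's reagent): conjugate hydride addition to the acrylate generates the copper ester enolate regiospecifically without base, and this closes ring A by a 5-(enolexo)-exo-trig aldol addition to the C14 ketone from the face anti to the lactam carbonyl C7 that leans under ring A, placing the new hydroxyl cis to C7 (sets C14; C4 is not controlled here and is erased in step 17).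

Step 17
Reactants: 28 tetracyclic β-hydroxy ester
Product: 31 tetracyclic cyclopentene ester (C4=C5; C14 OH), via selenide 29 (not isolated), via selenoxide 30 (not isolated)
Conditions: LiN(i-Pr)2 (2.3 equiv), THF, −78 °C; PhSeBr; then NaIO4, NaHCO3, THF/MeOH/H2O, rt
Reagents that add atoms: none
Why: Selenenylation of the β-alkoxide ester dianion (the ester α-H at C4 is now the only acidic C–H) and selenoxide syn-elimination, which can only run towards C5, should restore the C4=C5 double bond so that C4 can be set at the end by hydrogenation.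

Step 18
Reactants: 31 tetracyclic cyclopentene ester
Product: 33 primary alcohol (C22 OH on the C18 arm), via alkylborane 32 (not isolated)
Conditions: 9-BBN (3 equiv), THF, rt; then NaBO3·4H2O, H2O, rt
Reagents that add atoms: sodium perborate, [Na+].[O-]OB=O
Why: Hydroboration–oxidation: 9-BBN should add only to the terminal allyl alkene (the ester-conjugated C4=C5 and the tetrasubstituted C12=C13 alkenes are inert) with anti-Markovnikov selectivity, giving the C22 alcohol after mild perborate oxidation.

Step 19
Reactants: 33 primary alcohol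
Product: 34 aldehyde (C22 CHO)
Conditions: Dess–Martin periodinane, NaHCO3, CH2Cl2, 0 °C → rt
Reagents that add atoms: none
Why: Dess–Martin oxidation of the primary alcohol to the aldehyde under buffered conditions; the tertiary C14 hydroxyl cannot be oxidised.

Step 20
Reactants: 34 aldehyde; 35 2-bromopropene
Product: 36 allylic alcohol (C22 carbinol bearing the isopropenyl group; C22 epimers)
Conditions: CrCl2 (5 equiv), NiCl2 (2 mol%), DMF, rt
Reagents that add atoms: none
Why: Nozaki–Hiyama–Kishi coupling: the isopropenylchromium reagent adds to the aldehyde selectively in the presence of the ester, lactam and ketal, and the two C22 epimers converge in step 21.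

Step 21
Reactants: 36 allylic alcohol
Product: 37 isopropenyl ketone (C22 C=O; C23=C24)
Conditions: Dess–Martin periodinane, NaHCO3, CH2Cl2, rt
Reagents that add atoms: none
Why: Dess–Martin oxidation of the secondary allylic alcohol should give the isopropenyl ketone that serves as the Michael acceptor.

Step 22
Reactants: 37 isopropenyl ketone
Product: 38 NH-lactam with the free C17 enone and the isopropenyl ketone
Conditions: (NH4)2Ce(NO3)6 (4 equiv), MeCN/H2O (4:1), 0 °C → rt
Reagents that add atoms: water, O
Why: Oxidative N-debenzylation (single-electron oxidation of the anisyl ring, then hydrolysis of the N-acyliminium ion) should free the lactam N–H, and the acidic aqueous medium should hydrolyse the dioxolane at the same time, regenerating the C17 enone, which can no longer aromatise because C14 is quaternary.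

Step 23
Reactants: 38 NH-lactam
Product: 39 pentacyclic lactam (ring E closed; C4=C5; C19 OTBDPS)
Conditions: Cs2CO3 (0.5 equiv), MeCN, 0.002 M, 40 °C
Reagents that add atoms: none
Why: Intramolecular aza-Michael addition: the caesium lactamate adds through N8 to the terminal carbon C24 of the isopropenyl ketone, helped by the C18 arm being axial on ring D and lying over N8, and protonation of the enolate under equilibrating conditions should place the C23 methyl in the more stable orientation on ring E (sets C23; see the assumption).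

Step 24
Reactants: 39 pentacyclic lactam
Product: 40 C19 TBDPS ether of the deacetyl target
Conditions: H2 (1 atm), [Ir(cod)(PCy3)(py)]PF6 (10 mol%), CH2Cl2, rt
Reagents that add atoms: none
Why: Hydroxyl-directed homogeneous hydrogenation (Crabtree's catalyst): iridium bound to the C14 hydroxyl should deliver hydrogen to the same, exposed face of the C4=C5 ester alkene, so that C4–H ends cis to the hydroxyl and the ester trans (sets C4), while the tetrasubstituted conjugated C12=C13 bond is too hindered to react.

Step 25
Reactants: 40 C19 TBDPS ether of the deacetyl target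
Product: 41 deacetyl target (C19 primary alcohol)
Conditions: HF·pyridine, pyridine/THF, 0 °C → rt
Reagents that add atoms: none
Why: Fluoride-mediated desilylation under slightly acidic conditions avoids base, so the C4 ester centre, the β-hydroxy ester and the β-amido ketone are not put at risk.

Step 26
Reactants: 41 deacetyl target
Product: 42 CNP0211170.1
Conditions: Ac2O, pyridine, DMAP (cat.), CH2Cl2, 0 °C
Reagents that add atoms: acetic anhydride, CC(=O)OC(C)=O
Why: Acetylation of the primary alcohol; the tertiary C14 hydroxyl does not react under these mild conditions, so 42 should be obtained.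

Compound list
1 | 2,2-dimethoxyacetaldehyde | COC(OC)C=O | starting material
2 | nitromethane | C[N+](=O)[O-] | starting material
3 | 3,3-dimethoxy-1-nitropropan-2-ol (racemic; not isolated) | COC(OC)C(O)C[N+](=O)[O-] | intermediate
4 | 3,3-dimethoxy-1-nitropropan-2-yl trifluoroacetate (not isolated) | COC(OC)C(OC(=O)C(F)(F)F)C[N+](=O)[O-] | intermediate
5 | (E)-3,3-dimethoxy-1-nitroprop-1-ene | COC(OC)/C=C/[N+](=O)[O-] | intermediate
6 | methyl 4-oxobutanoate | COC(=O)CCC=O | starting material
7 | methyl (3S,4S)-3-formyl-5,5-dimethoxy-4-(nitromethyl)pentanoate | [O-][N+](=O)C[C@@H](C(OC)OC)[C@@H](C=O)CC(=O)OC | intermediate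
8 | (2S,3S)-4,4-dimethoxy-2-(2-methoxy-2-oxoethyl)-3-(nitromethyl)butanoic acid | [O-][N+](=O)C[C@@H](C(OC)OC)[C@@H](C(=O)O)CC(=O)OC | intermediate
9 | (2S,3S)-3-(aminomethyl)-4,4-dimethoxy-2-(2-methoxy-2-oxoethyl)butanoic acid (not isolated) | NC[C@@H](C(OC)OC)[C@@H](C(=O)O)CC(=O)OC | intermediate
10 | (4S,5S)-5-(dimethoxymethyl)-2-oxopiperidine-4-carboxylic acid | C1C(=O)NC[C@@H](C(OC)OC)[C@H]1C(=O)O | intermediate
11 | 4-methoxybenzyl (4S,5S)-5-(dimethoxymethyl)-1-(4-methoxybenzyl)-2-oxopiperidine-4-carboxylate | C1C(=O)N(Cc2ccc(OC)cc2)C[C@@H](C(OC)OC)[C@H]1C(=O)OCc3ccc(OC)cc3 | intermediate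
12 | allyl bromide | C=CCBr | starting material
13 | 4-methoxybenzyl (4S,5S)-4-allyl-5-(dimethoxymethyl)-1-(4-methoxybenzyl)-2-oxopiperidine-4-carboxylate | C1C(=O)N(Cc2ccc(OC)cc2)C[C@@H](C(OC)OC)[C@]1(C(=O)OCc3ccc(OC)cc3)CC=C | intermediate
14 | (4S,5S)-4-allyl-5-(dimethoxymethyl)-4-(hydroxymethyl)-1-(4-methoxybenzyl)piperidin-2-one | C1C(=O)N(Cc2ccc(OC)cc2)C[C@@H](C(OC)OC)[C@]1(CO)CC=C | intermediate
15 | (4S,5S)-4-allyl-4-[(tert-butyldiphenylsilyloxy)methyl]-5-(dimethoxymethyl)-1-(4-methoxybenzyl)piperidin-2-one | C1C(=O)N(Cc2ccc(OC)cc2)C[C@@H](C(OC)OC)[C@]1(CO[Si](c3ccccc3)(c4ccccc4)C(C)(C)C)CC=C | intermediate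
16 | methyl acrylate | C=CC(=O)OC | starting material
17 | methyl 3-(lactam-3-yl)-2-(phenylselanyl)propanoate, the α-selanyl ester of 15 (epimer mixture; not isolated) | COC(=O)C([Se]c5ccccc5)CC1C(=O)N(Cc2ccc(OC)cc2)C[C@@H](C(OC)OC)[C@]1(CO[Si](c3ccccc3)(c4ccccc4)C(C)(C)C)CC=C | intermediate
18 | selenoxide of 17 (not isolated) | COC(=O)C([Se](=O)c5ccccc5)CC1C(=O)N(Cc2ccc(OC)cc2)C[C@@H](C(OC)OC)[C@]1(CO[Si](c3ccccc3)(c4ccccc4)C(C)(C)C)CC=C | intermediate
19 | methyl (E)-3-[4-allyl-4-(TBDPS-oxymethyl)-5-(dimethoxymethyl)-1-PMB-2-oxopiperidin-3-yl]acrylate (C6 epimers; C10, C18 as in 15) | COC(=O)/C=C/C1C(=O)N(Cc2ccc(OC)cc2)C[C@@H](C(OC)OC)[C@]1(CO[Si](c3ccccc3)(c4ccccc4)C(C)(C)C)CC=C | intermediate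
20 | methyl (E)-3-[4-allyl-4-(TBDPS-oxymethyl)-5-formyl-1-PMB-2-oxopiperidin-3-yl]acrylate (C6 epimers) | COC(=O)/C=C/C1C(=O)N(Cc2ccc(OC)cc2)C[C@@H](C=O)[C@]1(CO[Si](c3ccccc3)(c4ccccc4)C(C)(C)C)CC=C | intermediate
21 | cyclohexane-1,3-dione | O=C1CCCC(=O)C1 | starting material
22 | 2-alkylidenecyclohexane-1,3-dione from 20 (not isolated) | COC(=O)/C=C/C1C(=O)N(Cc2ccc(OC)cc2)C[C@@H](C=C5C(=O)CCCC5=O)[C@]1(CO[Si](c3ccccc3)(c4ccccc4)C(C)(C)C)CC=C | intermediate
23 | lactam-tethered 2-alkylcyclohexane-1,3-dione (C6 epimers) | COC(=O)/C=C/C1C(=O)N(Cc2ccc(OC)cc2)C[C@@H](CC5C(=O)CCCC5=O)[C@]1(CO[Si](c3ccccc3)(c4ccccc4)C(C)(C)C)CC=C | intermediate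
24 | lactam-tethered β-chloroenone, substrate of the key step (C6 epimers) | COC(=O)/C=C/C1C(=O)N(Cc2ccc(OC)cc2)C[C@@H](CC5=C(Cl)CCCC5=O)[C@]1(CO[Si](c3ccccc3)(c4ccccc4)C(C)(C)C)CC=C | intermediate
25 | tricyclic enone lactam, product of the key step | COC(=O)/C=C/[C@@]12C(=O)N(Cc3ccc(OC)cc3)C[C@@H](CC4=C1CCCC4=O)[C@]2(CO[Si](c5ccccc5)(c6ccccc6)C(C)(C)C)CC=C | intermediate
26 | tricyclic ene-1,4-dione | COC(=O)/C=C/[C@@]12C(=O)N(Cc3ccc(OC)cc3)C[C@@H](CC4=C1C(=O)CCC4=O)[C@]2(CO[Si](c5ccccc5)(c6ccccc6)C(C)(C)C)CC=C | intermediate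
27 | C17 ethylene ketal of 26 | COC(=O)/C=C/[C@@]12C(=O)N(Cc3ccc(OC)cc3)C[C@@H](CC4=C1C(=O)CCC47OCCO7)[C@]2(CO[Si](c5ccccc5)(c6ccccc6)C(C)(C)C)CC=C | intermediate
28 | tetracyclic β-hydroxy ester, ring A closed (C4 epimers) | COC(=O)C1C[C@@]23C(=O)N(Cc4ccc(OC)cc4)C[C@@H](CC5=C2[C@]1(O)CCC56OCCO6)[C@]3(CO[Si](c7ccccc7)(c8ccccc8)C(C)(C)C)CC=C | intermediate
29 | C4 phenylselanyl derivative of 28 (not isolated) | COC(=O)C1([Se]c9ccccc9)C[C@@]23C(=O)N(Cc4ccc(OC)cc4)C[C@@H](CC5=C2[C@]1(O)CCC56OCCO6)[C@]3(CO[Si](c7ccccc7)(c8ccccc8)C(C)(C)C)CC=C | intermediate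
30 | selenoxide of 29 (not isolated) | COC(=O)C1([Se](=O)c9ccccc9)C[C@@]23C(=O)N(Cc4ccc(OC)cc4)C[C@@H](CC5=C2[C@]1(O)CCC56OCCO6)[C@]3(CO[Si](c7ccccc7)(c8ccccc8)C(C)(C)C)CC=C | intermediate
31 | tetracyclic cyclopentene ester (C4=C5) | COC(=O)C1=C[C@@]23C(=O)N(Cc4ccc(OC)cc4)C[C@@H](CC5=C2[C@]1(O)CCC56OCCO6)[C@]3(CO[Si](c7ccccc7)(c8ccccc8)C(C)(C)C)CC=C | intermediate
32 | B-alkyl-9-borabicyclo[3.3.1]nonane from 31 (not isolated) | COC(=O)C1=C[C@@]23C(=O)N(Cc4ccc(OC)cc4)C[C@@H](CC5=C2[C@]1(O)CCC56OCCO6)[C@]3(CO[Si](c7ccccc7)(c8ccccc8)C(C)(C)C)CCCB9C%10CCCC9CCC%10 | intermediate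
33 | primary alcohol (C22 OH) | COC(=O)C1=C[C@@]23C(=O)N(Cc4ccc(OC)cc4)C[C@@H](CC5=C2[C@]1(O)CCC56OCCO6)[C@]3(CO[Si](c7ccccc7)(c8ccccc8)C(C)(C)C)CCCO | intermediate
34 | aldehyde (C22 CHO) | COC(=O)C1=C[C@@]23C(=O)N(Cc4ccc(OC)cc4)C[C@@H](CC5=C2[C@]1(O)CCC56OCCO6)[C@]3(CO[Si](c7ccccc7)(c8ccccc8)C(C)(C)C)CCC=O | intermediate
35 | 2-bromopropene | CC(Br)=C | starting material
36 | allylic alcohol (C22 epimers) | COC(=O)C1=C[C@@]23C(=O)N(Cc4ccc(OC)cc4)C[C@@H](CC5=C2[C@]1(O)CCC56OCCO6)[C@]3(CO[Si](c7ccccc7)(c8ccccc8)C(C)(C)C)CCC(O)C(C)=C | intermediate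
37 | isopropenyl ketone | COC(=O)C1=C[C@@]23C(=O)N(Cc4ccc(OC)cc4)C[C@@H](CC5=C2[C@]1(O)CCC56OCCO6)[C@]3(CO[Si](c7ccccc7)(c8ccccc8)C(C)(C)C)CCC(=O)C(C)=C | intermediate
38 | NH-lactam with free C17 enone | COC(=O)C1=C[C@@]23C(=O)NC[C@@H](CC5=C2[C@]1(O)CCC5=O)[C@]3(CO[Si](c7ccccc7)(c8ccccc8)C(C)(C)C)CCC(=O)C(C)=C | intermediate
39 | pentacyclic lactam, ring E closed (C4=C5; C19 OTBDPS) | COC(=O)C1=C[C@@]23C(=O)N4C[C@@H](CC5=C2[C@]1(O)CCC5=O)[C@]3(CO[Si](c6ccccc6)(c7ccccc7)C(C)(C)C)CCC(=O)[C@H](C)C4 | intermediate
40 | C19 TBDPS ether of the deacetyl target | COC(=O)[C@@H]1C[C@@]23C(=O)N4C[C@@H](CC5=C2[C@]1(O)CCC5=O)[C@]3(CO[Si](c6ccccc6)(c7ccccc7)C(C)(C)C)CCC(=O)[C@H](C)C4 | intermediate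
41 | deacetyl target (C19 primary alcohol) | COC(=O)[C@@H]1C[C@@]23C(=O)N4C[C@@H](CC5=C2[C@]1(O)CCC5=O)[C@]3(CO)CCC(=O)[C@H](C)C4 | intermediate
42 | CNP0211170.1 | COC(=O)[C@@H]1C[C@@]23C(=O)N4C[C@@H](CC5=C2[C@]1(O)CCC5=O)[C@]3(COC(C)=O)CCC(=O)[C@H](C)C4 | target

Total step count: 26. Longest linear sequence: 26 steps (1 → 42).

Steps most likely to fail

Step 13 (key step). The ring closure joins a tertiary carbanion to a fully substituted alkene carbon next to a quaternary centre, so it may be outrun by intermolecular substitution, stall at the reversible carbonyl-addition stage, or be diverted by γ-deprotonation of the chloroenone. Fallback, setting out from 24 and returning to 25: a palladium-catalysed intramolecular enolate alkenylation with Pd(OAc)2, P(t-Bu)3·HBF4 and K3PO4 in toluene at 80 °C. Zerovalent palladium inserts into the C13–Cl bond of the vinylogous acid chloride, the soft C6 carbanion replaces chloride on divalent palladium, and reductive elimination forms C6–C13. The bond is then made by cross-coupling at the metal and no longer by attack on the crowded alkene carbon; no new compound arises (entry F0).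

Step 16. Hydride may be transferred to the C14 ketone in place of the acrylate, the copper enolate may be protonated before it cyclises, or ring A may close on the wrong face of the ketone under kinetic control, which cannot be corrected later. Fallback, setting out from 27 and returning to 31 (28–30 are bypassed): a thiolate-triggered Michael–aldol sequence run under equilibrating conditions. Me2AlSPh in CH2Cl2 (−78 → 0 °C) adds sulfur to C5 and the aluminium enolate closes ring A reversibly, so the carbinol centre can settle under thermodynamic control, giving the β-phenylthio aldol adduct F1. NaIO4 in aqueous methanol oxidises sulfur to give the sulfoxide F2, and heating in toluene (110 °C, CaCO3) expels benzenesulfenic acid by syn-elimination towards C4 to give 31.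

Step 23. Closure of the nine-membered ring E through the weakly nucleophilic lactam nitrogen may not compete with intermolecular addition, may revert by retro-Michael opening, or the C23 centre may equilibrate to the unwanted epimer. Fallback, setting out from 36 and returning to 39: an irreversible N-allylation followed by an epoxide rearrangement. CBr4/PPh3 in CH2Cl2 converts the secondary allylic alcohol into the primary allylic bromide F3 (the untransposed secondary bromide would react in the same sense by SN2′). (NH4)2Ce(NO3)6 in aqueous MeCN removes PMB and the dioxolane to give the NH-lactam bromide F4. KN(SiMe3)2 in THF at high dilution alkylates N8 and closes ring E as the cycloalkene F5. mCPBA epoxidises the only electron-rich alkene to give the epoxide F6. BF3·OEt2 at −78 °C then triggers a Meinwald rearrangement (hydride shift from C22 to the tertiary cation at C23) to give ketone 39, whose C23 centre can be equilibrated with mild base if required.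

Further compounds
F0 | step 13 | none | none
F1 | step 16 | β-phenylthio aldol adduct (PhS on C5; ring A closed; C4 and C5 epimers) | COC(=O)C1C(Sc9ccccc9)[C@@]23C(=O)N(Cc4ccc(OC)cc4)C[C@@H](CC5=C2[C@]1(O)CCC56OCCO6)[C@]3(CO[Si](c7ccccc7)(c8ccccc8)C(C)(C)C)CC=C
F2 | step 16 | sulfoxide of F1 | COC(=O)C1C(S(=O)c9ccccc9)[C@@]23C(=O)N(Cc4ccc(OC)cc4)C[C@@H](CC5=C2[C@]1(O)CCC56OCCO6)[C@]3(CO[Si](c7ccccc7)(c8ccccc8)C(C)(C)C)CC=C
F3 | step 23 | primary allylic bromide (C22=C23; C24 bromide; N-PMB; C17 ketal) | COC(=O)C1=C[C@@]23C(=O)N(Cc4ccc(OC)cc4)C[C@@H](CC5=C2[C@]1(O)CCC56OCCO6)[C@]3(CO[Si](c7ccccc7)(c8ccccc8)C(C)(C)C)CCC=C(C)CBr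
F4 | step 23 | NH-lactam allylic bromide (C17 enone free) | COC(=O)C1=C[C@@]23C(=O)NC[C@@H](CC5=C2[C@]1(O)CCC5=O)[C@]3(CO[Si](c7ccccc7)(c8ccccc8)C(C)(C)C)CCC=C(C)CBr
F5 | step 23 | ring-E cycloalkene (C22=C23) | COC(=O)C1=C[C@@]23C(=O)N4C[C@@H](CC5=C2[C@]1(O)CCC5=O)[C@]3(CO[Si](c6ccccc6)(c7ccccc7)C(C)(C)C)CCC=C(C)C4
F6 | step 23 | C22–C23 epoxide of F5 | COC(=O)C1=C[C@@]23C(=O)N4C[C@@H](CC5=C2[C@]1(O)CCC5=O)[C@]3(CO[Si](c6ccccc6)(c7ccccc7)C(C)(C)C)CCC8OC8(C)C4
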